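**Plan**

1. Atom labels: C1 (ring-fusion carbon with CH3), C2 (CH–OAc), C3 (CH2), C4 (C(OH)–iPr), C5 (ring-fusion CH), C6 (CH–O-aroyl), C7 (CH2), C8 (=C–CH3), C9 (=CH), C10 (CH2); ring A is the cyclopentane C1–C5, ring B the cycloheptene C1/C5–C10.
2. Enabling feature: on ring A the oxygens at C2 and C4 stand 1,3 across the C3 methylene and C4 is a tertiary carbinol bearing isopropyl. This is the retron of an aldol between the C3 enolate of a C2 ketone and a C4 isopropyl ketone held trans on ring B.
3. Retrosynthesis: cut the C6 and C2 ester C–O bonds, return C2 to a ketone, cut C3–C4 (ring A), then C3–Br, the C2 carbonyl (back to a vinyl group), C8=C9 (ring B), C4–isopropyl, C1–C5 ([3,3]), the allyl ester C–O and C7–C8.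
4. Forward: epoxide opening and transesterification join the chain, an Ireland–Claisen rearrangement forms C1–C5, metathesis closes ring B, Wacker oxidation and bromination arm C2–C3, and a samarium enolate aldol closes ring A last.
5. Stereochemistry: C6 from ethyl (R)-3,4-epoxybutanoate; C5 from C6 through a lithium chelate (anti); C1 from the chair transition state and the (E)-alkene; C4 from the ring B substituents in the aldol closure; C2 from hydroxyl-directed hydride delivery.

Key step: step 10

Assumption: ethyl (R)-3,4-epoxybutanoate is used as the purchased (R)-enantiomer; copper-catalysed Grignard attack occurs at its CH2 terminus, so its stereocentre is carried into C6 unchanged.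

**Step 1**
Reactants: 1 pent-1-en-4-yne
Product: 3 (2E)-3-methylhexa-2,5-dien-1-ol, via alkenyldimethylalane 2 (not isolated)
Conditions: Me3Al (2.0 equiv), Cp2ZrCl2 (0.2 equiv), CH2Cl2, 0 to 23 °C; then (CH2O)n, THF, 0 to 23 °C; aq. HCl
Reagents that add atoms: trimethylaluminium, C[Al](C)C; formaldehyde (as paraformaldehyde), C=O
Why: Negishi zirconium-catalysed carboalumination adds methyl and aluminium syn across the terminal alkyne (methyl to the internal carbon) and leaves the isolated alkene untouched, so trapping the alkenylalane with formaldehyde should give the allylic alcohol with the allyl group trans to CH2OH.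

**Step 2**
Reactants: 4 ethyl (R)-3,4-epoxybutanoate
Product: 5 ethyl (3S)-3-hydroxy-5-methylhex-5-enoate
Conditions: isopropenylmagnesium bromide (1.5 equiv), CuI (0.1 equiv), THF, −40 to −20 °C; aqueous work-up
Reagents that add atoms: isopropenylmagnesium bromide, CC(=C)[Mg]Br
Why: copper-catalysed Grignard opening of a terminal epoxide is an SN2 attack at the unsubstituted carbon that outpaces addition to the ester at low temperature, so C7–C8 forms and the carbinol centre (C6) keeps its arrangement, the descriptor changing from R to S through priority only.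

**Step 3**
Reactants: 5 ethyl (3S)-3-hydroxy-5-methylhex-5-enoate; 3 (2E)-3-methylhexa-2,5-dien-1-ol
Product: 6 (2E)-3-methylhexa-2,5-dien-1-yl (3S)-3-hydroxy-5-methylhex-5-enoate
Conditions: 3 (2.0 equiv), Ti(OEt)4 (0.2 equiv), toluene, 100 °C, 4 Å molecular sieves (removal of EtOH)
Reagents that add atoms: none
Why: titanate-mediated transesterification is neutral, tolerates a free β-hydroxyl and an allylic alcohol without dehydration or allylic transposition, and is driven by removal of ethanol.

**Step 4**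
Reactants: 6 (2E)-3-methylhexa-2,5-dien-1-yl (3S)-3-hydroxy-5-methylhex-5-enoate
Product: 8 (2S,3S)-3-hydroxy-5-methyl-2-[(3S)-3-methylhexa-1,5-dien-3-yl]hex-5-enoic acid, via dilithium enolate alkoxide 7 (not isolated)
Conditions: LiN(iPr)2 (2.2 equiv), THF, −78 °C; then 23 to 60 °C; aq. HCl
Reagents that add atoms: none
Why: in this dianionic Ireland–Claisen rearrangement of an allyl β-hydroxy ester the lithium-bridged enolate alkoxide holds C6 cis to the enolate oxygen, the allyl unit reaches C5 on the chelate face opposite the C7 chain (the sense of a Fráter–Seebach alkylation, so C5 is anti to C6–O), and the chair transition state with the (E)-alkene places the allyl group equatorial and the methyl axial, which fixes the quaternary C1 relative to C5.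

**Step 5**
Reactants: 8 (2S,3S)-3-hydroxy-5-methyl-2-[(3S)-3-methylhexa-1,5-dien-3-yl]hex-5-enoic acid
Product: 10 (2S,3S)-3-[(tert-butyldimethylsilyl)oxy]-5-methyl-2-[(3S)-3-methylhexa-1,5-dien-3-yl]hex-5-enoic acid, via bis-silyl derivative 9 (not isolated)
Conditions: TBSOTf (2.5 equiv), 2,6-lutidine (4 equiv), CH2Cl2, −78 to 0 °C; then AcOH/THF/H2O, 23 °C
Reagents that add atoms: tert-butyldimethylsilyl trifluoromethanesulfonate, CC(C)(C)[Si](C)(C)OS(=O)(=O)C(F)(F)F
Why: the silyl triflate silylates both the hindered secondary hydroxyl and the acid, and only the silyl ester is hydrolysed by dilute acetic acid, which leaves the secondary silyl ether and the 1,1-disubstituted alkene intact.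

**Step 6**
Reactants: 10 (2S,3S)-3-[(tert-butyldimethylsilyl)oxy]-5-methyl-2-[(3S)-3-methylhexa-1,5-dien-3-yl]hex-5-enoic acid
Product: 12 (4S,5S)-5-[(tert-butyldimethylsilyl)oxy]-2,7-dimethyl-4-[(3S)-3-methylhexa-1,5-dien-3-yl]oct-7-en-3-one, via acid chloride 11 (not isolated)
Conditions: 1-chloro-N,N,2-trimethylprop-1-en-1-amine (1.2 equiv), CH2Cl2, 0 to 23 °C; then iPrMgCl (1.3 equiv), CuI (0.1 equiv), THF, −78 °C
Reagents that add atoms: isopropylmagnesium chloride, CC(C)[Mg]Cl
Why: the α-chloroenamine forms the acid chloride under neutral conditions (no HCl to attack the silyl ether or the methallyl alkene) and copper-catalysed acylation of the Grignard reagent stops at the hindered ketone, the low temperature being chosen to avoid ketene formation and so keep C5.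

**Step 7**
Reactants: 12 (4S,5S)-5-[(tert-butyldimethylsilyl)oxy]-2,7-dimethyl-4-[(3S)-3-methylhexa-1,5-dien-3-yl]oct-7-en-3-one
Product: 13 1-[(1S,2S,7S)-7-[(tert-butyldimethylsilyl)oxy]-2-ethenyl-2,5-dimethylcyclohept-4-en-1-yl]-2-methylpropan-1-one
Conditions: second-generation Grubbs catalyst RuCl2(=CHPh)(PCy3)(H2IMes) (5 mol %), CH2Cl2 (5 mM), 40 °C
Reagents that add atoms: none
Why: in this ring-closing metathesis the catalyst loads on the unhindered allyl terminus (C9), from which only the methallyl alkene (C8) can be reached to give the trisubstituted cycloheptene of ring B, whereas the vinyl group on the quaternary C1 is too hindered to initiate and could only close a four-membered ring with the allyl carbene.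

**Step 8**
Reactants: 13 1-[(1S,2S,7S)-7-[(tert-butyldimethylsilyl)oxy]-2-ethenyl-2,5-dimethylcyclohept-4-en-1-yl]-2-methylpropan-1-one
Product: 14 1-[(1S,2R,7S)-2-acetyl-7-[(tert-butyldimethylsilyl)oxy]-2,5-dimethylcyclohept-4-en-1-yl]-2-methylpropan-1-one
Conditions: PdCl2 (0.2 equiv), CuCl (1.0 equiv), O2 (1 atm), DMF/H2O (7:1), 23 to 40 °C
Reagents that add atoms: water, O
Why: Tsuji–Wacker oxidation with divalent palladium converts the monosubstituted vinyl group into the methyl ketone by Markovnikov hydroxypalladation (the standard route from γ,δ-unsaturated ketones to 1,4-diketones), and the trisubstituted ring alkene does not react.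

**Step 9**
Reactants: 14 1-[(1S,2R,7S)-2-acetyl-7-[(tert-butyldimethylsilyl)oxy]-2,5-dimethylcyclohept-4-en-1-yl]-2-methylpropan-1-one
Product: 16 1-[(1S,2R,7S)-2-(2-bromoacetyl)-7-[(tert-butyldimethylsilyl)oxy]-2,5-dimethylcyclohept-4-en-1-yl]-2-methylpropan-1-one, via trimethylsilyl enol ether 15 (not isolated)
Conditions: Me3SiCl (3 equiv), LiN(SiMe3)2 (1.2 equiv), THF, −78 °C (in situ quench); then N-bromosuccinimide (1.05 equiv), THF, −78 to −40 °C
Reagents that add atoms: N-bromosuccinimide, O=C1CCC(=O)N1Br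
Why: kinetic enolisation can readily take only the acetyl methyl group (its other α carbon is quaternary, while C5–H and the isopropyl methine are tertiary and shielded), in situ silylation intercepts the enolate before it can add to the C4 ketone, and the silyl enol ether is brominated by N-bromosuccinimide far faster than the ring alkene.

**Step 10**
Reactants: 16 1-[(1S,2R,7S)-2-(2-bromoacetyl)-7-[(tert-butyldimethylsilyl)oxy]-2,5-dimethylcyclohept-4-en-1-yl]-2-methylpropan-1-one
Product: 18 (3R,3aS,4S,8aR)-4-[(tert-butyldimethylsilyl)oxy]-3-hydroxy-6,8a-dimethyl-3-(propan-2-yl)-3,3a,4,5,8,8a-hexahydroazulen-1(2H)-one, via diiodosamarium enolate 17 (not isolated)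
Conditions: SmI2 (2.2 equiv, 0.1 M in THF), THF, −78 to −20 °C; aq. NH4Cl
Reagents that add atoms: none
Why: Two single-electron transfers from divalent samarium cleave the C3–Br bond and give the oxygen-bound trivalent samarium enolate of the C2 ketone, whose C3 carbon adds to the C4 isopropyl ketone while the metal bridges both oxygens. The closest known reaction type is the SmI2-promoted intramolecular Reformatsky-type aldol of α-halo carbonyl compounds, with the base-mediated aldol cyclisation of 1,4-diketones as the classical counterpart. Ring A closes in a 5-(enolendo)-exo-trig mode between two side-chain carbons on the trans-disposed C1 and C5, a closure that is slow for a free enolate but is assisted by the oxophilic chelating metal and cannot disturb the ring fusion. The new C4 centre is controlled by the substrate: the isopropyl group takes the face of C5–H, away from the C6 silyloxy branch and the C1 methyl group, so that the carbinol oxygen ends on the face of the C1 methyl. The step needs reduction of C–Br only and no loss of water; the α-bromo ketone is the sole group in 16 that SmI2 reduces in THF without additives (dialkyl ketone, silyl ether and alkene are inert), and the samarium aldolate of a tertiary carbinol does not dehydrate at low temperature.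

**Step 11**
Reactants: 18 (3R,3aS,4S,8aR)-4-[(tert-butyldimethylsilyl)oxy]-3-hydroxy-6,8a-dimethyl-3-(propan-2-yl)-3,3a,4,5,8,8a-hexahydroazulen-1(2H)-one
Product: 19 (1S,3R,3aS,4S,8aR)-4-[(tert-butyldimethylsilyl)oxy]-6,8a-dimethyl-3-(propan-2-yl)-1,2,3,3a,4,5,8,8a-octahydroazulene-1,3-diol
Conditions: Me4NBH(OAc)3 (5 equiv), MeCN/AcOH (1:1), −30 to 0 °C
Reagents that add atoms: none
Why: in this Evans–Saksena reduction the tertiary C4 hydroxyl exchanges onto boron and the alkoxyborohydride delivers hydride within the molecule to the face of the C2 carbonyl on which C4–O lies, which should give the 1,3-anti diol (C2–OH trans to C4–OH) against the steric bias of the C1 methyl, the reagent being too weak to reduce the ketone intermolecularly.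

**Step 12**
Reactants: 19 (1S,3R,3aS,4S,8aR)-4-[(tert-butyldimethylsilyl)oxy]-6,8a-dimethyl-3-(propan-2-yl)-1,2,3,3a,4,5,8,8a-octahydroazulene-1,3-diol
Product: 20 (1S,3R,3aS,4S,8aR)-4-[(tert-butyldimethylsilyl)oxy]-3-hydroxy-6,8a-dimethyl-3-(propan-2-yl)-1,2,3,3a,4,5,8,8a-octahydroazulen-1-yl acetate
Conditions: Ac2O (3 equiv), pyridine, DMAP (0.1 equiv), CH2Cl2, 0 to 23 °C
Reagents that add atoms: acetic anhydride, CC(=O)OC(C)=O
Why: nucleophile-catalysed acylation takes the secondary C2 hydroxyl only, because the C4 hydroxyl is tertiary and flanked by the isopropyl group and the ring fusion.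

**Step 13**
Reactants: 20 (1S,3R,3aS,4S,8aR)-4-[(tert-butyldimethylsilyl)oxy]-3-hydroxy-6,8a-dimethyl-3-(propan-2-yl)-1,2,3,3a,4,5,8,8a-octahydroazulen-1-yl acetate
Product: 21 (1S,3R,3aS,4S,8aR)-3,4-dihydroxy-6,8a-dimethyl-3-(propan-2-yl)-1,2,3,3a,4,5,8,8a-octahydroazulen-1-yl acetate
Conditions: HF·pyridine, pyridine/THF, 0 to 23 °C
Reagents that add atoms: none
Why: pyridine-buffered hydrogen fluoride cleaves the secondary silyl ether without forming an alkoxide, so the C2 acetate should neither migrate nor be cleaved and the tertiary carbinol is not ionised.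

**Step 14**
Reactants: 22 4-hydroxybenzoic acid
Product: 24 4-[(tert-butyldimethylsilyl)oxy]benzoic acid, via bis-silyl derivative 23 (not isolated)
Conditions: TBSCl (2.3 equiv), imidazole (5 equiv), DMF, 23 °C; then AcOH/THF/H2O, 23 °C
Reagents that add atoms: tert-butylchlorodimethylsilane, CC(C)(C)[Si](C)(C)Cl
Why: silylation of phenol and acid followed by selective hydrolysis of the much more labile silyl ester masks the phenol, so that it cannot compete as a nucleophile in the esterification.

**Step 15**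
Reactants: 21 (1S,3R,3aS,4S,8aR)-3,4-dihydroxy-6,8a-dimethyl-3-(propan-2-yl)-1,2,3,3a,4,5,8,8a-octahydroazulen-1-yl acetate; 24 4-[(tert-butyldimethylsilyl)oxy]benzoic acid
Product: 25 (1S,3R,3aS,4S,8aR)-1-(acetyloxy)-3-hydroxy-6,8a-dimethyl-3-(propan-2-yl)-1,2,3,3a,4,5,8,8a-octahydroazulen-4-yl 4-[(tert-butyldimethylsilyl)oxy]benzoate
Conditions: DCC (1.6 equiv), DMAP (0.5 equiv), CH2Cl2, 23 °C
Reagents that add atoms: none
Why: Steglich esterification acylates the secondary C6 hydroxyl, while the tertiary C4 hydroxyl is inert under these conditions.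

**Step 16**
Reactants: 25 (1S,3R,3aS,4S,8aR)-1-(acetyloxy)-3-hydroxy-6,8a-dimethyl-3-(propan-2-yl)-1,2,3,3a,4,5,8,8a-octahydroazulen-4-yl 4-[(tert-butyldimethylsilyl)oxy]benzoate
Product: 26 (1S,3R,3aS,4S,8aR)-1-(acetyloxy)-3-hydroxy-6,8a-dimethyl-3-(propan-2-yl)-1,2,3,3a,4,5,8,8a-octahydroazulen-4-yl 4-hydroxybenzoate
Conditions: Bu4NF (1.1 equiv), AcOH (1.1 equiv), THF, 0 °C
Reagents that add atoms: none
Why: aryl silyl ethers are cleaved by fluoride within minutes, and the acetic acid buffer keeps the medium non-basic so that neither the acetate nor the benzoate ester should be touched.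

**Compound list**

1 | pent-1-en-4-yne | C=CCC#C | starting material
2 | dimethyl[(1E)-2-methylpenta-1,4-dien-1-yl]alane | C=CC/C(C)=C/[Al](C)C | intermediate
3 | (2E)-3-methylhexa-2,5-dien-1-ol | C=CC/C(C)=C/CO | intermediate
4 | ethyl (R)-3,4-epoxybutanoate (ethyl 2-[(2R)-oxiran-2-yl]acetate) | C1[C@H](O1)CC(=O)OCC | starting material
5 | ethyl (3S)-3-hydroxy-5-methylhex-5-enoate | C=C(C)C[C@H](O)CC(=O)OCC | intermediate
6 | (2E)-3-methylhexa-2,5-dien-1-yl (3S)-3-hydroxy-5-methylhex-5-enoate | C=CC/C(C)=C/COC(=O)C[C@@H](O)CC(C)=C | intermediate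
7 | dilithium enolate alkoxide of 6 (enolate oxygen cis to C6, lithium-bridged) | [Li+].[Li+].C=CC/C(C)=C/CO/C([O-])=C/[C@@H]([O-])CC(C)=C | intermediate
8 | (2S,3S)-3-hydroxy-5-methyl-2-[(3S)-3-methylhexa-1,5-dien-3-yl]hex-5-enoic acid | C=C[C@](C)(CC=C)[C@H](C(=O)O)[C@@H](O)CC(C)=C | intermediate
9 | tert-butyldimethylsilyl (2S,3S)-3-[(tert-butyldimethylsilyl)oxy]-5-methyl-2-[(3S)-3-methylhexa-1,5-dien-3-yl]hex-5-enoate | C=C[C@](C)(CC=C)[C@H](C(=O)O[Si](C)(C)C(C)(C)C)[C@@H](O[Si](C)(C)C(C)(C)C)CC(C)=C | intermediate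
10 | (2S,3S)-3-[(tert-butyldimethylsilyl)oxy]-5-methyl-2-[(3S)-3-methylhexa-1,5-dien-3-yl]hex-5-enoic acid | C=C[C@](C)(CC=C)[C@H](C(=O)O)[C@@H](O[Si](C)(C)C(C)(C)C)CC(C)=C | intermediate
11 | (2S,3S)-3-[(tert-butyldimethylsilyl)oxy]-5-methyl-2-[(3S)-3-methylhexa-1,5-dien-3-yl]hex-5-enoyl chloride | C=C[C@](C)(CC=C)[C@H](C(Cl)=O)[C@@H](O[Si](C)(C)C(C)(C)C)CC(C)=C | intermediate
12 | (4S,5S)-5-[(tert-butyldimethylsilyl)oxy]-2,7-dimethyl-4-[(3S)-3-methylhexa-1,5-dien-3-yl]oct-7-en-3-one | C=C[C@](C)(CC=C)[C@H](C(=O)C(C)C)[C@@H](O[Si](C)(C)C(C)(C)C)CC(C)=C | intermediate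
13 | 1-[(1S,2S,7S)-7-[(tert-butyldimethylsilyl)oxy]-2-ethenyl-2,5-dimethylcyclohept-4-en-1-yl]-2-methylpropan-1-one | C=C[C@]1(C)CC=C(C)C[C@H](O[Si](C)(C)C(C)(C)C)[C@H]1C(=O)C(C)C | intermediate
14 | 1-[(1S,2R,7S)-2-acetyl-7-[(tert-butyldimethylsilyl)oxy]-2,5-dimethylcyclohept-4-en-1-yl]-2-methylpropan-1-one | CC(=O)[C@]1(C)CC=C(C)C[C@H](O[Si](C)(C)C(C)(C)C)[C@H]1C(=O)C(C)C | intermediate
15 | 1-[(1S,2R,7S)-7-[(tert-butyldimethylsilyl)oxy]-2,5-dimethyl-2-{1-[(trimethylsilyl)oxy]ethenyl}cyclohept-4-en-1-yl]-2-methylpropan-1-one | C=C(O[Si](C)(C)C)[C@]1(C)CC=C(C)C[C@H](O[Si](C)(C)C(C)(C)C)[C@H]1C(=O)C(C)C | intermediate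
16 | 1-[(1S,2R,7S)-2-(2-bromoacetyl)-7-[(tert-butyldimethylsilyl)oxy]-2,5-dimethylcyclohept-4-en-1-yl]-2-methylpropan-1-one | BrCC(=O)[C@]1(C)CC=C(C)C[C@H](O[Si](C)(C)C(C)(C)C)[C@H]1C(=O)C(C)C | intermediate
17 | diiodosamarium enolate of the C2 ketone (O-bound trivalent samarium, C2=C3) | C=C(O[Sm](I)I)[C@]1(C)CC=C(C)C[C@H](O[Si](C)(C)C(C)(C)C)[C@H]1C(=O)C(C)C | intermediate
18 | (3R,3aS,4S,8aR)-4-[(tert-butyldimethylsilyl)oxy]-3-hydroxy-6,8a-dimethyl-3-(propan-2-yl)-3,3a,4,5,8,8a-hexahydroazulen-1(2H)-one | O=C1C[C@@](O)(C(C)C)[C@@H]2[C@@H](O[Si](C)(C)C(C)(C)C)CC(C)=CC[C@@]12C | intermediate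
19 | (1S,3R,3aS,4S,8aR)-4-[(tert-butyldimethylsilyl)oxy]-6,8a-dimethyl-3-(propan-2-yl)-1,2,3,3a,4,5,8,8a-octahydroazulene-1,3-diol | O[C@H]1C[C@@](O)(C(C)C)[C@@H]2[C@@H](O[Si](C)(C)C(C)(C)C)CC(C)=CC[C@@]12C | intermediate
20 | (1S,3R,3aS,4S,8aR)-4-[(tert-butyldimethylsilyl)oxy]-3-hydroxy-6,8a-dimethyl-3-(propan-2-yl)-1,2,3,3a,4,5,8,8a-octahydroazulen-1-yl acetate | CC(=O)O[C@H]1C[C@@](O)(C(C)C)[C@@H]2[C@@H](O[Si](C)(C)C(C)(C)C)CC(C)=CC[C@@]12C | intermediate
21 | (1S,3R,3aS,4S,8aR)-3,4-dihydroxy-6,8a-dimethyl-3-(propan-2-yl)-1,2,3,3a,4,5,8,8a-octahydroazulen-1-yl acetate | CC(=O)O[C@H]1C[C@@](O)(C(C)C)[C@@H]2[C@@H](O)CC(C)=CC[C@@]12C | intermediate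
22 | 4-hydroxybenzoic acid | OC(=O)c1ccc(O)cc1 | starting material
23 | tert-butyldimethylsilyl 4-[(tert-butyldimethylsilyl)oxy]benzoate | CC(C)(C)[Si](C)(C)OC(=O)c1ccc(O[Si](C)(C)C(C)(C)C)cc1 | intermediate
24 | 4-[(tert-butyldimethylsilyl)oxy]benzoic acid | OC(=O)c1ccc(O[Si](C)(C)C(C)(C)C)cc1 | intermediate
25 | (1S,3R,3aS,4S,8aR)-1-(acetyloxy)-3-hydroxy-6,8a-dimethyl-3-(propan-2-yl)-1,2,3,3a,4,5,8,8a-octahydroazulen-4-yl 4-[(tert-butyldimethylsilyl)oxy]benzoate | CC(=O)O[C@H]1C[C@@](O)(C(C)C)[C@@H]2[C@@H](OC(=O)c3ccc(O[Si](C)(C)C(C)(C)C)cc3)CC(C)=CC[C@@]12C | intermediate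
26 | (1S,3R,3aS,4S,8aR)-1-(acetyloxy)-3-hydroxy-6,8a-dimethyl-3-(propan-2-yl)-1,2,3,3a,4,5,8,8a-octahydroazulen-4-yl 4-hydroxybenzoate | CC(=O)O[C@H]1C[C@@](O)(C(C)C)[C@@H]2[C@@H](OC(=O)c3ccc(O)cc3)CC(C)=CC[C@@]12C | target

**Step count**

Total: 16 steps. Longest linear sequence: 14 steps (from 4 through steps 2 to 13, 15 and 16; the branch from 1 through steps 1, 3 to 13, 15 and 16 has the same length).

**Steps most likely to fail**

Step 10. The samarium enolate may be protonated, or the hindered aldolate may revert, before the slow 5-(enolendo) closure onto the doubly α-branched C4 ketone is secured; facial selectivity at C4 may also be poor. The fallback sets out from 14. The trimethylsilyl enol ether 15 is isolated (first half of step 9, non-aqueous work-up) and the same C3–C4 bond is closed by an intramolecular Mukaiyama aldol (TiCl4, CH2Cl2, −78 °C), in which the Lewis acid activates the C4 ketone and the transition state is open. Aqueous work-up returns the route at 18. This fallback passes through no compound outside the list (F0).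

Step 4. The aggregated dianion may rearrange too slowly at the temperature it tolerates because the allyl terminus is fully substituted, or the chelate may open on heating so that facial selectivity at C5 erodes. The fallback sets out from 6. The C6 hydroxyl is protected as the silyl ether F1 (TBSCl, imidazole, DMF). The silyl ketene acetal F2 with C6 cis to the silyloxy group is generated (LiN(iPr)2, Me3SiCl, THF/DMPU, −78 °C) and left to rearrange at 23 to 50 °C to the trimethylsilyl ester F3. Here the enolate geometry is set by the polar co-solvent and the facial bias by allylic strain at the C6 stereocentre in place of the chelate. Hydrolysis of the silyl ester (AcOH/THF/H2O) returns the route at 10, so that step 5 is not needed.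

Step 6. The acid chloride may form a ketene, with loss of the C5 configuration, or acyl transfer may fail at the congested carbonyl. The fallback sets out from 10. The acid is reduced to the primary alcohol F4 (LiAlH4, THF, 0 °C) and oxidised to the aldehyde F5 (Dess–Martin periodinane, NaHCO3, CH2Cl2). Addition of iPrMgCl (THF, −78 °C) should give the secondary alcohol F6 as a mixture of carbinol epimers, and a second Dess–Martin oxidation returns the route at 12. The aldehyde accepts the Grignard reagent without an acyl leaving group, and no ketene can form.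

**Further compounds**

F0 | step 10 | none | none
F1 | step 4 | (2E)-3-methylhexa-2,5-dien-1-yl (3S)-3-[(tert-butyldimethylsilyl)oxy]-5-methylhex-5-enoate | C=CC/C(C)=C/COC(=O)C[C@@H](O[Si](C)(C)C(C)(C)C)CC(C)=C
F2 | step 4 | trimethylsilyl ketene acetal of F1 (C6 cis to OSiMe3) | C=CC/C(C)=C/CO/C(O[Si](C)(C)C)=C/[C@@H](O[Si](C)(C)C(C)(C)C)CC(C)=C
F3 | step 4 | trimethylsilyl (2S,3S)-3-[(tert-butyldimethylsilyl)oxy]-5-methyl-2-[(3S)-3-methylhexa-1,5-dien-3-yl]hex-5-enoate | C=C[C@](C)(CC=C)[C@H](C(=O)O[Si](C)(C)C)[C@@H](O[Si](C)(C)C(C)(C)C)CC(C)=C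
F4 | step 6 | (2R,3S)-3-[(tert-butyldimethylsilyl)oxy]-5-methyl-2-[(3S)-3-methylhexa-1,5-dien-3-yl]hex-5-en-1-ol | C=C[C@](C)(CC=C)[C@H](CO)[C@@H](O[Si](C)(C)C(C)(C)C)CC(C)=C
F5 | step 6 | (2S,3S)-3-[(tert-butyldimethylsilyl)oxy]-5-methyl-2-[(3S)-3-methylhexa-1,5-dien-3-yl]hex-5-enal | C=C[C@](C)(CC=C)[C@H](C=O)[C@@H](O[Si](C)(C)C(C)(C)C)CC(C)=C
F6 | step 6 | (4R,5S)-5-[(tert-butyldimethylsilyl)oxy]-2,7-dimethyl-4-[(3S)-3-methylhexa-1,5-dien-3-yl]oct-7-en-3-ol (both C3 epimers) | C=C[C@](C)(CC=C)[C@H](C(O)C(C)C)[C@@H](O[Si](C)(C)C(C)(C)C)CC(C)=C
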